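The numbers in the tables stem from a simulated flask for substances that don't exist; scatter was added.

The amounts of free starting material in the earlier runs, taken as fractions of the charge, fell along a progress curve that I could count in half-times.

| flask | starting material | protic impurity | remark | time |
|---|---|---|---|---|
| north-west | 0.050 M | 1.7 mM | run made earlier |  |
| north | 0.050 M | 3.8 mM | run made earlier |  |
| south | 0.10 M | 2.5 mM | run made earlier |  |
| flask | 0.050 M | 2.50 mM |  | 4.0 h |

| run | time / h | starting material / % | intermediate A / % | intermediate B / % | target / % | isomer of the product / % | intermediate C / % |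
|---|---|---|---|---|---|---|---|
| north-west | 0.417 | 90.4 | 3.5 | 0.7 | 0 | 0.4 | 0 |
| north-west | 1.00 | 80.9 | 8.3 | 0.9 | 0 | 0.1 | 0 |
| north-west | 2.00 | 67.6 | 13.5 | 1.9 | 0.6 | 0.4 | 0 |
| north-west | 3.00 | 58.1 | 17.3 | 4.4 | 0.3 | 0 | 0.3 |
| north | 0.250 | 92.9 | 2.0 | 0 | 0.2 | 0 | 0 |
| north | 0.667 | 82.6 | 5.8 | 0 | 0 | 0.1 | 0.1 |
| north | 1.33 | 72.5 | 9.5 | 1.1 | 0 | 0.3 | 0.4 |
| north | 3.00 | 55.3 | 16.7 | 4.5 | 0.1 | 0 | 0.2 |
| south | 0.417 | 90.2 | 4.7 | 0.1 | 0.3 | 0.3 | 0 |
| south | 1.00 | 80.9 | 8.6 | 0.4 | 0.3 | 0 | 0.4 |
| south | 2.00 | 68.1 | 13.7 | 1.9 | 0 | 0.4 | 0.6 |
| south | 3.00 | 59.6 | 17.8 | 4.7 | 0 | 0.6 | 0.7 |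

(standard deviation of a reading: 0.3 percentage points)

- a reading or a percentage of starting material is of its free form alone

- the largest share of what was charged as starting material, at 4.0 h belongs to (intermediate B / intermediate C / intermediate A / starting material / target / isomer of the product)
- the largest share itself, whichever of these holds it, in percent of the starting material charged

In the north-west run, the reciprocal of the fraction left, less one, rose in a straight line with time. The south run, with twice the charge, read 59.6% at 3.00 h against 58.1%, so I reckoned in fractions. I called the time at which that line reaches one, and the fraction left is half, the half-time. The north-west run gave 4.16 h and the north run 3.71 h. Interpolating on protic impurity, at 5.00% of the charge in the flask, I got a half-time of 3.99 h.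

My curve for the flask therefore began with a slope of 0.251 h⁻¹ and passed 57.1% at 3.00 h. It reached 49.9% at 4.0 h, by then a quarter as steep. It put a quarter of the charge at 12.0 h, and the readings showed no level. Intermediate A rose 3.8 percentage points in the last hour of the north-west run, and one more such step gave 21.1%, well below starting material, so I drew no crossing.

The forecast named starting material at 50.5%, a little above my figure, with “a slope of about 0.25”.

    intermediate C → target (k = 0.0800 h⁻¹)
    target ⇌ isomer of the product (K = 1.30, k = 0.610 h⁻¹)
    starting material + protic impurity → quenched substrate (k = 41.0 M⁻¹ h⁻¹)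
    intermediate A → intermediate B (k = 0.160 h⁻¹)
    starting material → intermediate A (k = 0.100 h⁻¹)
    starting material ⇌ dormant form (K = 0.500, k = 0.0940 h⁻¹)
    intermediate B → intermediate C (k = 0.0950 h⁻¹)

The flask held starting material at 49.9%, with intermediate A at 19.7%, and 4.0 h was 1.00 of my half-times. In the flask, the asked time was shorter than the 6.9 h half-life of starting material by its step to intermediate A. Intermediate A in the flask was still made 1.59 times as fast as it went on to intermediate B, each step taken net, at 4.00 h. The neighbour flask left until 15 h held 19.8% starting material, against 21.0% by the half-time, and its largest share had passed to intermediate B, at 24.5%.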